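**Retrosynthetic overview**

1. The six methoxymethyl (MOM) ethers come off last. Before that, the aroyl-bearing ring carbon C1 (cyclohexene numbering: C1 aroyl, C2 benzofuranyl, C3 olefinic CH, C4 C-CH3, C5 CH2, C6 dihydroxyphenyl) is released from a temporary lactone carbonyl that ties it to the ortho-oxygen of the C6 aryl ring; decarboxylation and equilibration then give the all-trans ring.
2. The cyclohexene is disconnected at the C3=C4 double bond (aldol condensation of an aldehyde α-carbon with a methyl ketone) and at C1–C2 (conjugate addition to a cinnamaldehyde). Both bonds form in one amine-catalysed domino; a formyl group on C3 is the temporary activator and is removed with rhodium.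
3. Enabling feature: from the aroyl C=O through C1, C6 and C5 to C4 the ring holds a 1,5-dicarbonyl pattern (C4 is a latent methyl-ketone carbon), C2 and C3 are the β- and α-carbons of an enal, and the 2-OH of the C6 aryl ring can close a six-membered lactone onto C1 (a 3-aroyl-3,4-dihydrocoumarin), which turns C1 into a 1,3-dicarbonyl nucleophile.
4. Fragments: a keto lactone from a ring-A β-keto ester (from resorcinol), a salicylaldehyde and acetone (asymmetric Michael addition sets C6); an enal from a 2-arylbenzofuran-5-carbaldehyde (Sonogashira coupling/cyclization, then Wittig homologation).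
5. Ring order: the furan ring of the benzofuran and the pyranone ring of the coumarin are made first (separately), then the cyclohexene (key step); the lactone ring is opened afterwards.

Key step: step 14

Abbreviations: MOM = methoxymethyl; ArA = 2,4-bis(methoxymethoxy)-3-(3-methylbut-2-en-1-yl)phenyl; ArB = 2-[3,5-bis(methoxymethoxy)phenyl]-6-(methoxymethoxy)-1-benzofuran-5-yl.

Assumption: the primary-amine thiourea of step 7 is taken to deliver acetone to one face of C4, by analogy with related 3-aroylcoumarins (the catalyst enantiomer that gives the (4S) lactone is meant), and the adduct is written as the open 3,4-trans keto form although a cyclic hemiketal tautomer may be present.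

**Route**

Step 1
Reactants: 1 resorcinol
Product: 2 1,3-bis(methoxymethoxy)benzene
Conditions: MOMCl, i-Pr2NEt, CH2Cl2, 0 °C to rt
Reagents that add atoms: chloromethyl methyl ether, COCCl
Why: O-alkylation of both phenols (MOM protection) gives the bis-acetal needed for directed metalation.

Step 2
Reactants: 2 1,3-bis(methoxymethoxy)benzene
Product: 3 1,3-bis(methoxymethoxy)-2-(3-methylbut-2-en-1-yl)benzene
Conditions: n-BuLi, THF, 0 °C to rt; CuI (10 mol%), prenyl bromide, −20 °C to rt
Reagents that add atoms: 1-bromo-3-methylbut-2-ene, CC(C)=CCBr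
Why: Directed ortho-metalation at C2 between the two MOM ethers, followed by copper-assisted SN2 allylation at the primary carbon of prenyl bromide.

Step 3
Reactants: 3 1,3-bis(methoxymethoxy)-2-(3-methylbut-2-en-1-yl)benzene
Product: 4 1-ArA-ethan-1-one
Conditions: n-BuLi, TMEDA, THF, 0 °C; N-methoxy-N-methylacetamide, −78 to 0 °C; H2O
Reagents that add atoms: N-methoxy-N-methylacetamide, CC(=O)N(C)OC
Why: A second directed ortho-metalation next to a MOM ether (C4) and acylation by the N-methoxy-N-methylamide, whose chelated tetrahedral adduct prevents over-addition.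

Step 4
Reactants: 4 1-ArA-ethan-1-one
Product: 5 ethyl 3-ArA-3-oxopropanoate
Conditions: NaH, CO(OEt)2, toluene, 90 °C; then AcOH
Reagents that add atoms: diethyl carbonate, CCOC(=O)OCC
Why: Crossed Claisen condensation of the methyl ketone enolate with diethyl carbonate, driven by deprotonation of the β-keto ester formed.

Step 5
Reactants: 6 2,4-dihydroxybenzaldehyde
Product: 7 2-hydroxy-4-(methoxymethoxy)benzaldehyde
Conditions: MOMCl (1.1 equiv), i-Pr2NEt, CH2Cl2, 0 °C
Reagents that add atoms: chloromethyl methyl ether, COCCl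
Why: Chemoselective O-alkylation of the free 4-OH, because the 2-OH is deactivated by its hydrogen bond to the formyl group.

Step 6
Reactants: 5 ethyl 3-ArA-3-oxopropanoate; 7 2-hydroxy-4-(methoxymethoxy)benzaldehyde
Product: 8 3-(ArA-carbonyl)-7-(methoxymethoxy)-2H-chromen-2-one
Conditions: piperidine (20 mol%), AcOH (20 mol%), EtOH, 78 °C
Reagents that add atoms: none
Why: Knoevenagel condensation followed by lactonization of the phenol onto the ester closes the pyranone ring and gives the doubly activated 3-aroylcoumarin.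

Step 7
Reactants: 8 3-(ArA-carbonyl)-7-(methoxymethoxy)-2H-chromen-2-one
Product: 9 (3R,4S)-3-(ArA-carbonyl)-7-(methoxymethoxy)-4-(2-oxopropyl)-3,4-dihydro-2H-chromen-2-one
Conditions: 1-(trans-2-aminocyclohexyl)-3-[3,5-bis(trifluoromethyl)phenyl]thiourea (20 mol%; enantiomer chosen for the configuration of 9), PhCO2H (20 mol%), acetone/toluene, rt
Reagents that add atoms: acetone, CC(C)=O
Why: Enamine-mediated asymmetric Michael addition of acetone to C4 of the 3-aroylcoumarin, whose 1,3-dicarbonyl unit is held by the thiourea; the catalyst sets C4 (the later C6 of the cyclohexene) and C3 settles trans by enolization.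

Step 8
Reactants: 6 2,4-dihydroxybenzaldehyde
Product: 10 2,4-dihydroxy-5-iodobenzaldehyde
Conditions: ICl, AcOH, rt
Reagents that add atoms: iodine monochloride, ICl
Why: Electrophilic aromatic iodination at C5, the position para to the 2-OH and ortho to the 4-OH that is not flanked by both oxygens.

Step 9
Reactants: 11 3,5-dihydroxybenzaldehyde
Product: 12 3,5-bis(methoxymethoxy)benzaldehyde
Conditions: MOMCl, i-Pr2NEt, CH2Cl2, 0 °C to rt
Reagents that add atoms: chloromethyl methyl ether, COCCl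
Why: O-alkylation of both phenols (MOM protection) before the base-mediated homologation.

Step 10
Reactants: 12 3,5-bis(methoxymethoxy)benzaldehyde
Product: 13 1-ethynyl-3,5-bis(methoxymethoxy)benzene
Conditions: dimethyl (1-diazo-2-oxopropyl)phosphonate, K2CO3, MeOH, rt
Reagents that add atoms: dimethyl (1-diazo-2-oxopropyl)phosphonate, CC(=O)C(=[N+]=[N-])P(=O)(OC)OC
Why: Seyferth–Gilbert homologation: the diazomethylphosphonate anion freed by methanolysis olefinates the aldehyde, and loss of N2 with 1,2-hydrogen shift gives the terminal alkyne.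

Step 11
Reactants: 10 2,4-dihydroxy-5-iodobenzaldehyde; 13 1-ethynyl-3,5-bis(methoxymethoxy)benzene
Product: 14 2-[3,5-bis(methoxymethoxy)phenyl]-6-hydroxy-1-benzofuran-5-carbaldehyde
Conditions: PdCl2(PPh3)2 (5 mol%), CuI (10 mol%), Et3N, DMF, 70 °C
Reagents that add atoms: none
Why: Sonogashira coupling at the C–I bond, then 5-endo-dig addition of the adjacent 4-OH to the metal-activated alkyne closes the furan ring; the chelated 2-OH has no alkyne within reach.

Step 12
Reactants: 14 2-[3,5-bis(methoxymethoxy)phenyl]-6-hydroxy-1-benzofuran-5-carbaldehyde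
Product: 15 ArB-carbaldehyde
Conditions: MOMCl, i-Pr2NEt, DMAP (cat.), CH2Cl2, 40 °C
Reagents that add atoms: chloromethyl methyl ether, COCCl
Why: O-alkylation of the chelated phenol so that it cannot trap the later aldehyde as a lactol.

Step 13
Reactants: 15 ArB-carbaldehyde
Product: 16 (2E)-3-ArB-prop-2-enal
Conditions: Ph3P=CHCHO, toluene, 90 °C
Reagents that add atoms: (triphenylphosphoranylidene)acetaldehyde, O=CC=P(c1ccccc1)(c1ccccc1)c1ccccc1
Why: Wittig olefination with a stabilized ylide should give the (E)-enal by two-carbon homologation.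

Step 14
Reactants: 9 (3R,4S)-3-(ArA-carbonyl)-7-(methoxymethoxy)-4-(2-oxopropyl)-3,4-dihydro-2H-chromen-2-one; 16 (2E)-3-ArB-prop-2-enal
Product: 19 (6aR,7R,10aR)-6a-(ArA-carbonyl)-7-ArB-3-(methoxymethoxy)-9-methyl-6-oxo-6a,7,10,10a-tetrahydro-6H-benzo[c]chromene-8-carbaldehyde, via Michael adduct aldehyde 17 (not isolated), via aldol adduct 18 (not isolated)
Conditions: (S)-2-[diphenyl(trimethylsilyloxy)methyl]pyrrolidine (20 mol%), PhCO2H (20 mol%), toluene, rt to 45 °C
Reagents that add atoms: none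
Why: The secondary amine condenses with 16 to an (E)-iminium ion, to which the enol of the β-keto lactone 9 adds through C3 (conjugate addition, giving 17 and the bond between the aroyl-bearing and the benzofuranyl-bearing carbons); the resulting enamine then attacks the pendant methyl ketone, and the β-hydroxy aldehyde 18 loses water through its enamine (E1cB) to the conjugated enal, which creates the C8=C9 bond (C3=C4 of the target) and frees the catalyst. The closest known reaction type is the amine-catalysed iminium–enamine domino Michael/intramolecular aldol condensation (a formal [4+2] annulation of the Robinson kind) that converts 1,3-dicarbonyl or nitroalkane donors carrying a tethered carbonyl group and enals into cyclohexene carbaldehydes. The carbocycle is closed by a 6-(enolexo)-exo-trig aldol addition of the enamine carbon to the ketone carbonyl, followed by dehydration. C7 is set by the catalyst, whose diphenyl(trimethylsilyloxy)methyl group shields one face of the iminium ion so that C3 of 9 adds to the open face of the β-carbon; C6a is set by the resident C4 centre of 9 (attack anti to the 2-oxopropyl arm, hence the trans ring fusion) and is erased later, and the two carbinol-side centres of 18 vanish on dehydration. The step needs one of two possible aldol modes and a single position for the new double bond: the hindered secondary amine forms an enamine only with the aldehyde, the fully substituted C3 of 17 can neither enolize nor form a lactol, and water can only be lost towards the formyl-bearing carbon.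

Step 15
Reactants: 19 (6aR,7R,10aR)-6a-(ArA-carbonyl)-7-ArB-3-(methoxymethoxy)-9-methyl-6-oxo-6a,7,10,10a-tetrahydro-6H-benzo[c]chromene-8-carbaldehyde
Product: 20 (6aR,7S,10aR)-6a-(ArA-carbonyl)-7-ArB-3-(methoxymethoxy)-9-methyl-6a,7,10,10a-tetrahydro-6H-benzo[c]chromen-6-one
Conditions: RhCl(PPh3)3 (1.1 equiv), toluene, 110 °C
Reagents that add atoms: none
Why: Tsuji–Wilkinson decarbonylation (oxidative addition of the formyl C–H bond to monovalent rhodium, CO extrusion, reductive elimination) replaces the formyl group by hydrogen with the double bond kept in place; the descriptor at C7 changes only because the priorities change.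

Step 16
Reactants: 20 (6aR,7S,10aR)-6a-(ArA-carbonyl)-7-ArB-3-(methoxymethoxy)-9-methyl-6a,7,10,10a-tetrahydro-6H-benzo[c]chromen-6-one
Product: 22 ArA-[(1R,2R,6S)-2-ArB-6-[2-hydroxy-4-(methoxymethoxy)phenyl]-4-methylcyclohex-3-en-1-yl]methanone, via keto acid 21 (not isolated)
Conditions: LiOH·H2O, THF/H2O, rt; AcOH to pH 4–5, 55 °C; then DBU, MeOH, rt
Reagents that add atoms: none
Why: Saponification of the aryl lactone, decarboxylation of the β-keto acid 21 and base-mediated enolization should place the aroyl group equatorial, trans to both aryl groups, so that C1 is set under thermodynamic control (the hindered, electron-rich aryl ketone is not expected to undergo retro-Claisen cleavage).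

Step 17
Reactants: 22 ArA-[(1R,2R,6S)-2-ArB-6-[2-hydroxy-4-(methoxymethoxy)phenyl]-4-methylcyclohex-3-en-1-yl]methanone
Product: 23 [2,4-dihydroxy-3-(3-methylbut-2-en-1-yl)phenyl][(1R,2R,6S)-2-[2-(3,5-dihydroxyphenyl)-6-hydroxy-1-benzofuran-5-yl]-6-(2,4-dihydroxyphenyl)-4-methylcyclohex-3-en-1-yl]methanone (target)
Conditions: 3 M HCl, MeOH/THF, 45 °C
Reagents that add atoms: none
Why: Acid-catalysed acetal exchange with methanol should remove all six MOM ethers without touching the three stereocenters.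

**Compound list**

1 | resorcinol | Oc1cccc(O)c1 | starting material
2 | 1,3-bis(methoxymethoxy)benzene | COCOc1cccc(OCOC)c1 | intermediate
3 | 1,3-bis(methoxymethoxy)-2-(3-methylbut-2-en-1-yl)benzene | COCOc1cccc(OCOC)c1CC=C(C)C | intermediate
4 | 1-[2,4-bis(methoxymethoxy)-3-(3-methylbut-2-en-1-yl)phenyl]ethan-1-one | CC(=O)c1ccc(OCOC)c(CC=C(C)C)c1OCOC | intermediate
5 | ethyl 3-[2,4-bis(methoxymethoxy)-3-(3-methylbut-2-en-1-yl)phenyl]-3-oxopropanoate | CCOC(=O)CC(=O)c1ccc(OCOC)c(CC=C(C)C)c1OCOC | intermediate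
6 | 2,4-dihydroxybenzaldehyde | O=Cc1ccc(O)cc1O | starting material
7 | 2-hydroxy-4-(methoxymethoxy)benzaldehyde | O=Cc1ccc(OCOC)cc1O | intermediate
8 | 3-[2,4-bis(methoxymethoxy)-3-(3-methylbut-2-en-1-yl)benzoyl]-7-(methoxymethoxy)-2H-chromen-2-one | O=C1Oc2cc(OCOC)ccc2C=C1C(=O)c1ccc(OCOC)c(CC=C(C)C)c1OCOC | intermediate
9 | (3R,4S)-3-[2,4-bis(methoxymethoxy)-3-(3-methylbut-2-en-1-yl)benzoyl]-7-(methoxymethoxy)-4-(2-oxopropyl)-3,4-dihydro-2H-chromen-2-one (3,4-trans) | O=C1Oc2cc(OCOC)ccc2[C@@H](CC(C)=O)[C@@H]1C(=O)c1ccc(OCOC)c(CC=C(C)C)c1OCOC | intermediate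
10 | 2,4-dihydroxy-5-iodobenzaldehyde | O=Cc1cc(I)c(O)cc1O | intermediate
11 | 3,5-dihydroxybenzaldehyde | O=Cc1cc(O)cc(O)c1 | starting material
12 | 3,5-bis(methoxymethoxy)benzaldehyde | O=Cc1cc(OCOC)cc(OCOC)c1 | intermediate
13 | 1-ethynyl-3,5-bis(methoxymethoxy)benzene | C#Cc1cc(OCOC)cc(OCOC)c1 | intermediate
14 | 2-[3,5-bis(methoxymethoxy)phenyl]-6-hydroxy-1-benzofuran-5-carbaldehyde | O=Cc1cc2cc(-c3cc(OCOC)cc(OCOC)c3)oc2cc1O | intermediate
15 | 2-[3,5-bis(methoxymethoxy)phenyl]-6-(methoxymethoxy)-1-benzofuran-5-carbaldehyde | O=Cc1cc2cc(-c3cc(OCOC)cc(OCOC)c3)oc2cc1OCOC | intermediate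
16 | (2E)-3-{2-[3,5-bis(methoxymethoxy)phenyl]-6-(methoxymethoxy)-1-benzofuran-5-yl}prop-2-enal | O=C/C=C/c1cc2cc(-c3cc(OCOC)cc(OCOC)c3)oc2cc1OCOC | intermediate
17 | (3S)-3-{(3S,4R)-3-(ArA-carbonyl)-7-(methoxymethoxy)-2-oxo-4-(2-oxopropyl)-3,4-dihydro-2H-chromen-3-yl}-3-ArB-propanal (Michael adduct, not isolated) | O=C1Oc2cc(OCOC)ccc2[C@@H](CC(C)=O)[C@@]1([C@@H](CC=O)c1cc2cc(-c3cc(OCOC)cc(OCOC)c3)oc2cc1OCOC)C(=O)c1ccc(OCOC)c(CC=C(C)C)c1OCOC | intermediate
18 | 6a-(ArA-carbonyl)-7-ArB-9-hydroxy-3-(methoxymethoxy)-9-methyl-6-oxo-6a,7,8,9,10,10a-hexahydro-6H-benzo[c]chromene-8-carbaldehyde (aldol adduct, not isolated; C6a, C7 and C10a as in 19, C8 and C9 not defined because both are lost on dehydration) | O=C1Oc2cc(OCOC)ccc2[C@H]3CC(C)(O)C(C=O)[C@@H](c4cc5cc(-c6cc(OCOC)cc(OCOC)c6)oc5cc4OCOC)[C@]13C(=O)c1ccc(OCOC)c(CC=C(C)C)c1OCOC | intermediate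
19 | (6aR,7R,10aR)-6a-(ArA-carbonyl)-7-ArB-3-(methoxymethoxy)-9-methyl-6-oxo-6a,7,10,10a-tetrahydro-6H-benzo[c]chromene-8-carbaldehyde | O=C1Oc2cc(OCOC)ccc2[C@H]3CC(C)=C(C=O)[C@@H](c4cc5cc(-c6cc(OCOC)cc(OCOC)c6)oc5cc4OCOC)[C@]13C(=O)c1ccc(OCOC)c(CC=C(C)C)c1OCOC | intermediate
20 | (6aR,7S,10aR)-6a-(ArA-carbonyl)-7-ArB-3-(methoxymethoxy)-9-methyl-6a,7,10,10a-tetrahydro-6H-benzo[c]chromen-6-one | O=C1Oc2cc(OCOC)ccc2[C@H]3CC(C)=C[C@@H](c4cc5cc(-c6cc(OCOC)cc(OCOC)c6)oc5cc4OCOC)[C@]13C(=O)c1ccc(OCOC)c(CC=C(C)C)c1OCOC | intermediate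
21 | (1R,2S,6R)-1-(ArA-carbonyl)-2-ArB-6-[2-hydroxy-4-(methoxymethoxy)phenyl]-4-methylcyclohex-3-ene-1-carboxylic acid (not isolated) | CC(C)=CCc1c(OCOC)ccc(C(=O)[C@@]2(C(=O)O)[C@@H](c3ccc(OCOC)cc3O)CC(C)=C[C@H]2c2cc3cc(-c4cc(OCOC)cc(OCOC)c4)oc3cc2OCOC)c1OCOC | intermediate
22 | [2,4-bis(methoxymethoxy)-3-(3-methylbut-2-en-1-yl)phenyl][(1R,2R,6S)-2-{2-[3,5-bis(methoxymethoxy)phenyl]-6-(methoxymethoxy)-1-benzofuran-5-yl}-6-[2-hydroxy-4-(methoxymethoxy)phenyl]-4-methylcyclohex-3-en-1-yl]methanone | CC(C)=CCc1c(OCOC)ccc(C(=O)[C@@H]2[C@@H](c3ccc(OCOC)cc3O)CC(C)=C[C@H]2c2cc3cc(-c4cc(OCOC)cc(OCOC)c4)oc3cc2OCOC)c1OCOC | intermediate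
23 | [2,4-dihydroxy-3-(3-methylbut-2-en-1-yl)phenyl][(1R,2R,6S)-2-[2-(3,5-dihydroxyphenyl)-6-hydroxy-1-benzofuran-5-yl]-6-(2,4-dihydroxyphenyl)-4-methylcyclohex-3-en-1-yl]methanone | CC(C)=CCc1c(O)ccc(C(=O)[C@@H]2[C@@H](c3ccc(O)cc3O)CC(C)=C[C@H]2c2cc3cc(-c4cc(O)cc(O)c4)oc3cc2O)c1O | target

**Step count and risks**

Total step count: 17. Longest linear sequence: 10 steps (1, 2, 3, 4, 6, 7, 14, 15, 16, 17).

Steps most likely to fail:

1. Step 14. The conjugate addition at the fully substituted lactone carbon may be slow and reversible, the amine catalyst may be consumed by acyl transfer from the aryl lactone, and the resident centre of 9 may oppose the catalyst, so that the domino stalls before ring closure or gives poor facial selectivity at C7.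
 Fallback: it sets out from 9 and 16 and comes back at 17. Enal 16 is reduced (NaBH4, CeCl3·7H2O, MeOH, 0 °C) to (2E)-3-ArB-prop-2-en-1-ol F1, which is converted (ClCO2Me, pyridine, CH2Cl2) into methyl (2E)-3-ArB-prop-2-en-1-yl carbonate F2. A branched-selective asymmetric allylic alkylation of 9 with F2 ([Ir(cod)Cl]2, a binaphthol-derived phosphoramidite with a bis(1-phenylethyl)amino group, 1,5,7-triazabicyclo[4.4.0]dec-5-ene, THF, rt; ligand antipode chosen for the (S) allylic carbon) should give the vinyl keto lactone (3R,4R)-3-(ArA-carbonyl)-3-[(1S)-1-ArB-prop-2-en-1-yl]-7-(methoxymethoxy)-4-(2-oxopropyl)-3,4-dihydro-2H-chromen-2-one F3. Anti-Markovnikov hydroboration of its vinyl group (9-BBN, THF, 0 °C; H2O2, pH 7 buffer) should give the primary alcohol (3S,4R)-3-(ArA-carbonyl)-3-[(1S)-3-hydroxy-1-ArB-propyl]-7-(methoxymethoxy)-4-(2-oxopropyl)-3,4-dihydro-2H-chromen-2-one F4. Oxidation (Dess–Martin periodinane, NaHCO3, CH2Cl2) gives 17, which is cyclized and dehydrated to 19 with pyrrolidine/AcOH.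

2. Step 15. Oxidative addition and CO extrusion may be slow at the tetrasubstituted enal flanked by a quaternary and an aryl-bearing carbon, and a rhodium hydride may move the ring double bond.
 Fallback: it sets out from 9 and comes back at 20, so that the formyl group is never introduced. Methylenation of the methyl ketone of 9 (Ph3PCH3Br, KHMDS 2.2 equiv, THF, 0 °C; the first equivalent masks the 1,3-dicarbonyl unit as its enolate) should give (3R,4S)-3-(ArA-carbonyl)-7-(methoxymethoxy)-4-(2-methylprop-2-en-1-yl)-3,4-dihydro-2H-chromen-2-one F5. The same iridium-catalysed allylic alkylation with methyl (2E)-3-ArB-prop-2-en-1-yl carbonate F2 (made from 16 as in the first fallback) should give the diene (3R,4R)-3-(ArA-carbonyl)-3-[(1S)-1-ArB-prop-2-en-1-yl]-7-(methoxymethoxy)-4-(2-methylprop-2-en-1-yl)-3,4-dihydro-2H-chromen-2-one F6. Ring-closing metathesis (second-generation Grubbs catalyst, CH2Cl2, 40 °C) then forms the same ring double bond and gives 20.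

3. Step 17. During the protic-acid treatment needed to cleave six MOM ethers, the ortho-prenylphenol may cyclize to a chroman, a phenol may add to the trisubstituted ring alkene, or the 2-hydroxyaryl ketone may ketalize.
 Fallback: it sets out from 22 and comes back at 23. Silyl triflate-mediated exchange (Et3SiOTf, 2,2'-bipyridyl, CH2Cl2, 0 °C to rt) converts the aryl MOM ethers into aryl silyl ethers and silylates the free phenol, giving the heptakis(triethylsilyl) ether of the target F7. It is cleaved without protic acid (HF·pyridine, pyridine, THF, 0 °C) to 23.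

Further compounds
F1 | step 14 | (2E)-3-{2-[3,5-bis(methoxymethoxy)phenyl]-6-(methoxymethoxy)-1-benzofuran-5-yl}prop-2-en-1-ol | OC/C=C/c1cc2cc(-c3cc(OCOC)cc(OCOC)c3)oc2cc1OCOC
F2 | step 14 | methyl (2E)-3-{2-[3,5-bis(methoxymethoxy)phenyl]-6-(methoxymethoxy)-1-benzofuran-5-yl}prop-2-en-1-yl carbonate | COC(=O)OC/C=C/c1cc2cc(-c3cc(OCOC)cc(OCOC)c3)oc2cc1OCOC
F3 | step 14 | (3R,4R)-3-(ArA-carbonyl)-3-[(1S)-1-ArB-prop-2-en-1-yl]-7-(methoxymethoxy)-4-(2-oxopropyl)-3,4-dihydro-2H-chromen-2-one | O=C1Oc2cc(OCOC)ccc2[C@@H](CC(C)=O)[C@@]1([C@@H](C=C)c1cc2cc(-c3cc(OCOC)cc(OCOC)c3)oc2cc1OCOC)C(=O)c1ccc(OCOC)c(CC=C(C)C)c1OCOC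
F4 | step 14 | (3S,4R)-3-(ArA-carbonyl)-3-[(1S)-3-hydroxy-1-ArB-propyl]-7-(methoxymethoxy)-4-(2-oxopropyl)-3,4-dihydro-2H-chromen-2-one | O=C1Oc2cc(OCOC)ccc2[C@@H](CC(C)=O)[C@@]1([C@@H](CCO)c1cc2cc(-c3cc(OCOC)cc(OCOC)c3)oc2cc1OCOC)C(=O)c1ccc(OCOC)c(CC=C(C)C)c1OCOC
F5 | step 15 | (3R,4S)-3-(ArA-carbonyl)-7-(methoxymethoxy)-4-(2-methylprop-2-en-1-yl)-3,4-dihydro-2H-chromen-2-one | O=C1Oc2cc(OCOC)ccc2[C@@H](CC(C)=C)[C@@H]1C(=O)c1ccc(OCOC)c(CC=C(C)C)c1OCOC
F6 | step 15 | (3R,4R)-3-(ArA-carbonyl)-3-[(1S)-1-ArB-prop-2-en-1-yl]-7-(methoxymethoxy)-4-(2-methylprop-2-en-1-yl)-3,4-dihydro-2H-chromen-2-one | O=C1Oc2cc(OCOC)ccc2[C@@H](CC(C)=C)[C@@]1([C@@H](C=C)c1cc2cc(-c3cc(OCOC)cc(OCOC)c3)oc2cc1OCOC)C(=O)c1ccc(OCOC)c(CC=C(C)C)c1OCOC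
F7 | step 17 | heptakis(triethylsilyl) ether of 23, (1R,2R,6S) | CC(C)=CCc1c(O[Si](CC)(CC)CC)ccc(C(=O)[C@@H]2[C@@H](c3ccc(O[Si](CC)(CC)CC)cc3O[Si](CC)(CC)CC)CC(C)=C[C@H]2c2cc3cc(-c4cc(O[Si](CC)(CC)CC)cc(O[Si](CC)(CC)CC)c4)oc3cc2O[Si](CC)(CC)CC)c1O[Si](CC)(CC)CC
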